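**Strategy.** Ring A is disconnected at C4a–C5 and treated as a folded triketide, because its oxygens sit on C5, C7 and C8a while carbon is attached only at C4a. The precursor is a 4-benzyloxy-6-alkyl-2-pyranone whose side chain already holds ring B and the anti C2/C3 oxygens. Benzyloxide opens the lactone and the chain recloses by Claisen acylation, giving ring A as a 2-alkyl-5-benzyloxyresorcinol in one operation. That resorcinol is locally symmetric, so either hydroxyl can serve as O1 when ring C is closed by Mitsunobu inversion at C2. The side chain comes from a Sharpless kinetic-resolution epoxide opened by the lithiated pyranone.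

Key step: step 9

Remark: flavan numbering (O1, C2, C3, C4, C4a, C5–C8, C8a; ring B primed) is used for the corresponding atoms of all open-chain intermediates.

**Step 1**
Reactants: 1 3,4,5-trihydroxybenzaldehyde
Product: 2 3,5-dihydroxy-4-(methoxymethoxy)benzaldehyde
Conditions: MOMCl (1.0 equiv), iPr2NEt (1.1 equiv), DMF, 0 °C, Ar
Reagents that add atoms: chloromethyl methyl ether, COCCl
Why: The 4-hydroxyl, para to the formyl group, is by far the most acidic and is the only one ionised by one equivalent of amine base, so this Williamson-type monoalkylation should take place there.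

**Step 2**
Reactants: 2 3,5-dihydroxy-4-(methoxymethoxy)benzaldehyde
Product: 3 3,5-bis(benzyloxy)-4-(methoxymethoxy)benzaldehyde
Conditions: BnBr, K2CO3, DMF, rt
Reagents that add atoms: benzyl bromide, BrCc1ccccc1
Why: Williamson etherification of the two remaining phenols under conditions that leave the aryl MOM acetal and the aldehyde untouched.

**Step 3**
Reactants: 3 3,5-bis(benzyloxy)-4-(methoxymethoxy)benzaldehyde
Product: 4 rac-1-[3,5-bis(benzyloxy)-4-(methoxymethoxy)phenyl]prop-2-en-1-ol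
Conditions: CH2=CHMgBr, THF, −78 → 0 °C; then aq. NH4Cl
Reagents that add atoms: vinylmagnesium bromide, C=C[Mg]Br
Why: Grignard 1,2-addition to the aryl aldehyde gives the racemic secondary allylic alcohol, whose stereocentre is resolved in the next step.

**Step 4**
Reactants: 4 rac-1-[3,5-bis(benzyloxy)-4-(methoxymethoxy)phenyl]prop-2-en-1-ol
Product: 5 (S)-[3,5-bis(benzyloxy)-4-(methoxymethoxy)phenyl][(R)-oxiran-2-yl]methanol (anti epoxy alcohol)
Conditions: Ti(OiPr)4 (0.2 equiv), L-(+)-DIPT (0.25 equiv), t-BuOOH (0.6 equiv), 4 Å MS, CH2Cl2, −20 °C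
Reagents that add atoms: tert-butyl hydroperoxide, CC(C)(C)OO
Why: Sharpless kinetic resolution: with L-(+)-DIPT the (R)-enantiomer of 4 should be epoxidised fast, on the face that gives the erythro (anti) epoxy alcohol, which sets C2 as S and C3 as R, while the (S)-alcohol stays behind and is separated.

**Step 5**
Reactants: 5 (S)-[3,5-bis(benzyloxy)-4-(methoxymethoxy)phenyl][(R)-oxiran-2-yl]methanol
Product: 6 {(S)-[3,5-bis(benzyloxy)-4-(methoxymethoxy)phenyl][(R)-oxiran-2-yl]methoxy}triisopropylsilane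
Conditions: TIPSOTf, 2,6-lutidine, CH2Cl2, −78 → −20 °C
Reagents that add atoms: triisopropylsilyl trifluoromethanesulfonate, CC(C)[Si](C(C)C)(C(C)C)OS(=O)(=O)C(F)(F)F
Why: Low-temperature silylation of the secondary alcohol without touching the epoxide; the TIPS ether is chosen because it resists alkoxide, BF3 at −78 °C and 1,2-silyl migration to a neighbouring alkoxide.

**Step 6**
Reactants: 7 4-hydroxy-6-methyl-2H-pyran-2-one (triacetic acid lactone)
Product: 8 4-(benzyloxy)-6-methyl-2H-pyran-2-one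
Conditions: BnOH, PPh3, DIAD, THF, 0 °C → rt
Reagents that add atoms: benzyl alcohol, OCc1ccccc1
Why: Mitsunobu O-alkylation in which the acidic 4-hydroxyl (a vinylogous carboxylic acid) is the pronucleophile, giving the 4-O-benzyl ether and avoiding the C3-alkylation that benzyl halides can cause.

**Step 7**
Reactants: 8 4-(benzyloxy)-6-methyl-2H-pyran-2-one and 6 {(S)-[3,5-bis(benzyloxy)-4-(methoxymethoxy)phenyl][(R)-oxiran-2-yl]methoxy}triisopropylsilane
Product: 10 4-(benzyloxy)-6-{(3R,4S)-4-[3,5-bis(benzyloxy)-4-(methoxymethoxy)phenyl]-3-hydroxy-4-[(triisopropylsilyl)oxy]butyl}-2H-pyran-2-one, via lithiated pyranone 9 (not isolated)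
Conditions: 8 (2.5 equiv), LiN(iPr)2, THF, −78 °C; then 6, BF3·OEt2, −78 °C; aq. NH4Cl
Reagents that add atoms: none
Why: BF3-assisted SN2 opening of the terminal epoxide at its unhindered CH2 by the exocyclic carbanion of the pyranone (a vinylogous lactone enolate) forms C4–C4a, and C3 keeps its R configuration because its C–O bond is not broken.

**Step 8**
Reactants: 10 4-(benzyloxy)-6-{(3R,4S)-4-[3,5-bis(benzyloxy)-4-(methoxymethoxy)phenyl]-3-hydroxy-4-[(triisopropylsilyl)oxy]butyl}-2H-pyran-2-one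
Product: 11 4-(benzyloxy)-6-{(3R,4S)-4-[3,5-bis(benzyloxy)-4-(methoxymethoxy)phenyl]-3-(methoxymethoxy)-4-[(triisopropylsilyl)oxy]butyl}-2H-pyran-2-one
Conditions: MOMCl, iPr2NEt, Bu4NI (cat.), CH2Cl2, 0 → 40 °C
Reagents that add atoms: chloromethyl methyl ether, COCCl
Why: Alkylation of the secondary C3 alcohol to a base-stable acetal that later leaves together with the 4′-O-MOM group, so that O3 and O4′ are unveiled as a pair.

**Step 9**
Reactants: 11 4-(benzyloxy)-6-{(3R,4S)-4-[3,5-bis(benzyloxy)-4-(methoxymethoxy)phenyl]-3-(methoxymethoxy)-4-[(triisopropylsilyl)oxy]butyl}-2H-pyran-2-one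
Product: 14 5-(benzyloxy)-2-{(2R,3S)-3-[3,5-bis(benzyloxy)-4-(methoxymethoxy)phenyl]-2-(methoxymethoxy)-3-[(triisopropylsilyl)oxy]propyl}benzene-1,3-diol, via ring-opened benzyl ketoenoate 12 (not isolated), via cyclohexenedione 13 (not isolated)
Conditions: NaOCH2Ph (1 M in BnOH, 4 equiv), THF, 65 °C, Ar; then AcOH
Reagents that add atoms: none
Why: Benzyloxide adds to the lactone carbonyl (C5) and the ring opens at O–C8a to the benzyl (2E)-3-benzyloxy-5-oxoenoate 12, whose C6=C7 geometry, inherited from the pyranone, keeps the ester cis to the ketone arm; the reversibly formed C4a enolate of the C8a ketone then attacks C5, expels benzyloxide to give dione 13, and enolisation to the aromatic resorcinolate makes the sequence irreversible. The closest known reaction type is the alkoxide-induced isomerisation of 4-alkoxy-6-methyl-2-pyranones to 5-alkoxyresorcinols, together with the Claisen cyclisation of 3,5-dioxoalkanoates to phloroglucinols. Ring A closes by C4a–C5 bond formation in a 6-exo-trig Claisen (Dieckmann-type) acylation. No stereocentre is formed, and C2 (S) and C3 (R) are safe because they bear only base-stable ethers and have no acidic neighbour. The step needs C-acylation at C4a instead of reclosure to the pyranone through oxygen or reaction through the more acidic C8; reclosure is reversible and C8 could only close a four-membered ring, the C7 enol ether prevents deprotonation at C6 and keeps the ester electrophilic, and aromatisation is the only exit. Benzyloxide as the base makes transesterification and any addition–elimination at C7 degenerate.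

**Step 10**
Reactants: 14 5-(benzyloxy)-2-{(2R,3S)-3-[3,5-bis(benzyloxy)-4-(methoxymethoxy)phenyl]-2-(methoxymethoxy)-3-[(triisopropylsilyl)oxy]propyl}benzene-1,3-diol
Product: 15 5-(benzyloxy)-2-{(2R,3S)-3-[3,5-bis(benzyloxy)-4-(methoxymethoxy)phenyl]-3-hydroxy-2-(methoxymethoxy)propyl}benzene-1,3-diol
Conditions: Bu4NF (3 equiv), THF, 0 °C → rt
Reagents that add atoms: none
Why: Fluoride-mediated desilylation frees the C2 hydroxyl while the acetals and benzyl ethers are inert.

**Step 11**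
Reactants: 15 5-(benzyloxy)-2-{(2R,3S)-3-[3,5-bis(benzyloxy)-4-(methoxymethoxy)phenyl]-3-hydroxy-2-(methoxymethoxy)propyl}benzene-1,3-diol
Product: 16 (2R,3R)-7-(benzyloxy)-2-[3,5-bis(benzyloxy)-4-(methoxymethoxy)phenyl]-3-(methoxymethoxy)chroman-5-ol
Conditions: PPh3, DIAD, THF (0.01 M), 0 °C → rt
Reagents that add atoms: none
Why: Mitsunobu cyclodehydration: the C2 hydroxyl, the only free alcohol, is activated and displaced in a 6-exo-tet SN2 reaction by either of the two equivalent ring A phenols, which inverts C2 from S to R and so sets the 2,3-cis relationship next to the untouched C3 (R), the C3 MOM ether blocking any competing activation of O3.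

**Step 12**
Reactants: 16 (2R,3R)-7-(benzyloxy)-2-[3,5-bis(benzyloxy)-4-(methoxymethoxy)phenyl]-3-(methoxymethoxy)chroman-5-ol
Product: 17 (2R,3R)-5,7-bis(benzyloxy)-2-[3,5-bis(benzyloxy)-4-(methoxymethoxy)phenyl]-3-(methoxymethoxy)chromane
Conditions: BnBr, K2CO3, DMF, rt
Reagents that add atoms: benzyl bromide, BrCc1ccccc1
Why: Williamson benzylation caps the remaining O5 phenol so that only O3 and O4′ will be free for acylation.

**Step 13**
Reactants: 17 (2R,3R)-5,7-bis(benzyloxy)-2-[3,5-bis(benzyloxy)-4-(methoxymethoxy)phenyl]-3-(methoxymethoxy)chromane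
Product: 18 (2R,3R)-5,7-bis(benzyloxy)-2-[3,5-bis(benzyloxy)-4-hydroxyphenyl]chroman-3-ol
Conditions: HCl (3 M aq.), MeOH/THF, 45 °C
Reagents that add atoms: none
Why: Acid-catalysed acetal exchange with methanol cleaves the aryl and the alkyl MOM ether, while benzyl ethers and the chroman C2–O1 bond should withstand dilute acid at this temperature.

**Step 14**
Reactants: 18 (2R,3R)-5,7-bis(benzyloxy)-2-[3,5-bis(benzyloxy)-4-hydroxyphenyl]chroman-3-ol and 19 3,4,5-tris(benzyloxy)benzoic acid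
Product: 20 (2R,3R)-5,7-bis(benzyloxy)-2-{3,5-bis(benzyloxy)-4-[3,4,5-tris(benzyloxy)benzoyloxy]phenyl}chroman-3-yl 3,4,5-tris(benzyloxy)benzoate
Conditions: 19 (3 equiv), EDC·HCl, DMAP, CH2Cl2, rt
Reagents that add atoms: none
Why: Steglich esterification acylates the secondary C3 alcohol and the hindered 4′-phenol, the only free hydroxyls, without disturbing either stereocentre.

**Step 15**
Reactants: 20 (2R,3R)-5,7-bis(benzyloxy)-2-{3,5-bis(benzyloxy)-4-[3,4,5-tris(benzyloxy)benzoyloxy]phenyl}chroman-3-yl 3,4,5-tris(benzyloxy)benzoate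
Product: 21 epigallocatechin 3,4′-di-O-gallate
Conditions: H2 (1 atm), Pd(OH)2/C, THF/MeOH, rt
Reagents that add atoms: none
Why: Hydrogenolysis removes all ten benzyl ethers while both gallate esters persist, and the neutral medium with short contact time limits migration of the 4′-O-galloyl group to a neighbouring hydroxyl.

**Compound list**

1 | 3,4,5-trihydroxybenzaldehyde | O=Cc1cc(O)c(O)c(O)c1 | starting material
2 | 3,5-dihydroxy-4-(methoxymethoxy)benzaldehyde | COCOc1c(O)cc(C=O)cc1O | intermediate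
3 | 3,5-bis(benzyloxy)-4-(methoxymethoxy)benzaldehyde | COCOc1c(OCc2ccccc2)cc(C=O)cc1OCc2ccccc2 | intermediate
4 | rac-1-[3,5-bis(benzyloxy)-4-(methoxymethoxy)phenyl]prop-2-en-1-ol | COCOc1c(OCc2ccccc2)cc(C(O)C=C)cc1OCc2ccccc2 | intermediate
5 | (S)-[3,5-bis(benzyloxy)-4-(methoxymethoxy)phenyl][(R)-oxiran-2-yl]methanol | COCOc1c(OCc2ccccc2)cc([C@H](O)[C@H]3CO3)cc1OCc2ccccc2 | intermediate
6 | {(S)-[3,5-bis(benzyloxy)-4-(methoxymethoxy)phenyl][(R)-oxiran-2-yl]methoxy}triisopropylsilane | COCOc1c(OCc2ccccc2)cc([C@H](O[Si](C(C)C)(C(C)C)C(C)C)[C@H]3CO3)cc1OCc2ccccc2 | intermediate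
7 | 4-hydroxy-6-methyl-2H-pyran-2-one (triacetic acid lactone) | Cc1cc(O)cc(=O)o1 | starting material
8 | 4-(benzyloxy)-6-methyl-2H-pyran-2-one | Cc1cc(OCc2ccccc2)cc(=O)o1 | intermediate
9 | 4-(benzyloxy)-6-(lithiomethyl)-2H-pyran-2-one | [Li]Cc1cc(OCc2ccccc2)cc(=O)o1 | intermediate
10 | 4-(benzyloxy)-6-{(3R,4S)-4-[3,5-bis(benzyloxy)-4-(methoxymethoxy)phenyl]-3-hydroxy-4-[(triisopropylsilyl)oxy]butyl}-2H-pyran-2-one | COCOc1c(OCc2ccccc2)cc([C@H](O[Si](C(C)C)(C(C)C)C(C)C)[C@H](O)CCc3cc(OCc2ccccc2)cc(=O)o3)cc1OCc2ccccc2 | intermediate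
11 | 4-(benzyloxy)-6-{(3R,4S)-4-[3,5-bis(benzyloxy)-4-(methoxymethoxy)phenyl]-3-(methoxymethoxy)-4-[(triisopropylsilyl)oxy]butyl}-2H-pyran-2-one (key-step precursor) | COCOc1c(OCc2ccccc2)cc([C@H](O[Si](C(C)C)(C(C)C)C(C)C)[C@H](OCOC)CCc3cc(OCc2ccccc2)cc(=O)o3)cc1OCc2ccccc2 | intermediate
12 | benzyl (2E,8R,9S)-3-(benzyloxy)-9-[3,5-bis(benzyloxy)-4-(methoxymethoxy)phenyl]-8-(methoxymethoxy)-5-oxo-9-[(triisopropylsilyl)oxy]non-2-enoate | COCOc1c(OCc2ccccc2)cc([C@H](O[Si](C(C)C)(C(C)C)C(C)C)[C@H](OCOC)CCC(=O)C/C(OCc2ccccc2)=C\C(=O)OCc2ccccc2)cc1OCc2ccccc2 | intermediate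
13 | 5-(benzyloxy)-2-{(2R,3S)-3-[3,5-bis(benzyloxy)-4-(methoxymethoxy)phenyl]-2-(methoxymethoxy)-3-[(triisopropylsilyl)oxy]propyl}cyclohex-4-ene-1,3-dione (ring carbon C4a unspecified) | COCOc1c(OCc2ccccc2)cc([C@H](O[Si](C(C)C)(C(C)C)C(C)C)[C@H](OCOC)CC3C(=O)CC(OCc2ccccc2)=CC3=O)cc1OCc2ccccc2 | intermediate
14 | 5-(benzyloxy)-2-{(2R,3S)-3-[3,5-bis(benzyloxy)-4-(methoxymethoxy)phenyl]-2-(methoxymethoxy)-3-[(triisopropylsilyl)oxy]propyl}benzene-1,3-diol (key-step product) | COCOc1c(OCc2ccccc2)cc([C@H](O[Si](C(C)C)(C(C)C)C(C)C)[C@H](OCOC)Cc3c(O)cc(OCc2ccccc2)cc3O)cc1OCc2ccccc2 | intermediate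
15 | 5-(benzyloxy)-2-{(2R,3S)-3-[3,5-bis(benzyloxy)-4-(methoxymethoxy)phenyl]-3-hydroxy-2-(methoxymethoxy)propyl}benzene-1,3-diol | COCOc1c(OCc2ccccc2)cc([C@H](O)[C@H](OCOC)Cc3c(O)cc(OCc2ccccc2)cc3O)cc1OCc2ccccc2 | intermediate
16 | (2R,3R)-7-(benzyloxy)-2-[3,5-bis(benzyloxy)-4-(methoxymethoxy)phenyl]-3-(methoxymethoxy)chroman-5-ol | COCOc1c(OCc2ccccc2)cc([C@H]3Oc4cc(OCc2ccccc2)cc(O)c4C[C@H]3OCOC)cc1OCc2ccccc2 | intermediate
17 | (2R,3R)-5,7-bis(benzyloxy)-2-[3,5-bis(benzyloxy)-4-(methoxymethoxy)phenyl]-3-(methoxymethoxy)chromane | COCOc1c(OCc2ccccc2)cc([C@H]3Oc4cc(OCc2ccccc2)cc(OCc2ccccc2)c4C[C@H]3OCOC)cc1OCc2ccccc2 | intermediate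
18 | (2R,3R)-5,7-bis(benzyloxy)-2-[3,5-bis(benzyloxy)-4-hydroxyphenyl]chroman-3-ol | Oc1c(OCc2ccccc2)cc([C@H]3Oc4cc(OCc2ccccc2)cc(OCc2ccccc2)c4C[C@H]3O)cc1OCc2ccccc2 | intermediate
19 | 3,4,5-tris(benzyloxy)benzoic acid | OC(=O)c1cc(OCc2ccccc2)c(OCc2ccccc2)c(OCc2ccccc2)c1 | starting material
20 | (2R,3R)-5,7-bis(benzyloxy)-2-{3,5-bis(benzyloxy)-4-[3,4,5-tris(benzyloxy)benzoyloxy]phenyl}chroman-3-yl 3,4,5-tris(benzyloxy)benzoate | O=C(Oc1c(OCc2ccccc2)cc([C@H]3Oc4cc(OCc2ccccc2)cc(OCc2ccccc2)c4C[C@H]3OC(=O)c3cc(OCc2ccccc2)c(OCc2ccccc2)c(OCc2ccccc2)c3)cc1OCc2ccccc2)c1cc(OCc2ccccc2)c(OCc2ccccc2)c(OCc2ccccc2)c1 | intermediate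
21 | epigallocatechin 3,4′-di-O-gallate, (2R,3R) | O=C(Oc1c(O)cc([C@H]2Oc3cc(O)cc(O)c3C[C@H]2OC(=O)c2cc(O)c(O)c(O)c2)cc1O)c1cc(O)c(O)c(O)c1 | target

**Step count and risks**

Total step count: 15. Longest linear sequence: 14 steps (steps 1–5 and 7–15, from 1 to 21).

**Step 9 (key step).** The opened keto ester may return to the pyranone faster than the branched C4a enolate can acylate. It may also be drained through intermolecular condensation of the C8 dienolate, and the electron-rich resorcinolate may oxidise in the basic medium.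

Fallback, setting out from 6 and coming back at 17: ring A is brought in as a preformed arene. Commercial 3,5-bis(benzyloxy)phenol is protected as {2-[(3,5-bis(benzyloxy)phenoxy)methoxy]ethyl}trimethylsilane F1 (SEMCl, iPr2NEt, CH2Cl2). Ortho-lithiation beside the acetal oxygen (n-BuLi, THF, 0 °C; positions 2 and 6 are equivalent) should give [2,4-bis(benzyloxy)-6-{[2-(trimethylsilyl)ethoxy]methoxy}phenyl]lithium F2. F2 opens 6 at the terminal carbon with BF3·OEt2 at −78 °C to (1S,2R)-3-[2,4-bis(benzyloxy)-6-{[2-(trimethylsilyl)ethoxy]methoxy}phenyl]-1-[3,5-bis(benzyloxy)-4-(methoxymethoxy)phenyl]-1-[(triisopropylsilyl)oxy]propan-2-ol F3. MOMCl and iPr2NEt then give the 2-O-methoxymethyl ether of that alcohol F4. Bu4NF in THF/DMPU at 60 °C removes the aryl SEM group and the TIPS ether to 3,5-bis(benzyloxy)-2-{(2R,3S)-3-[3,5-bis(benzyloxy)-4-(methoxymethoxy)phenyl]-3-hydroxy-2-(methoxymethoxy)propyl}phenol F5. The Mitsunobu closure of step 11 applied to F5 gives 17 directly.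

**Step 7.** The delocalised pyranone anion may be too weak a nucleophile for the epoxide, and BF3 may instead induce rearrangement or unselective opening of the silyloxy epoxide.

Fallback, setting out from 6 and coming back at 11: the epoxide is replaced by an alkyl halide electrophile. Epoxide 6 is opened at its terminus with LiI and AcOH in THF to (1S,2S)-1-[3,5-bis(benzyloxy)-4-(methoxymethoxy)phenyl]-3-iodo-1-[(triisopropylsilyl)oxy]propan-2-ol F6. Protection with MOMCl and iPr2NEt gives {(1S,2S)-1-[3,5-bis(benzyloxy)-4-(methoxymethoxy)phenyl]-3-iodo-2-(methoxymethoxy)propoxy}triisopropylsilane F7. This primary iodide alkylates the lithiated pyranone 9 in THF/DMPU (−78 → −20 °C) without a Lewis acid and should give 11.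

**Step 11.** The activated benzylic C2–O bond may ionise, helped by the electron-rich ring B. That would erode the inversion and let the 2,3-trans epimer or an elimination product form.

Fallback, setting out from 15 and coming back at 16: substitution at C2 is replaced by a reduction at C2. The benzylic alcohol of 15 is oxidised with activated MnO2 (CH2Cl2, rt) to (R)-3-[4-(benzyloxy)-2,6-dihydroxyphenyl]-1-[3,5-bis(benzyloxy)-4-(methoxymethoxy)phenyl]-2-(methoxymethoxy)propan-1-one F8. Reductive etherification (Et3SiH, BF3·OEt2, CH2Cl2, −78 → −40 °C) then closes ring C. Hydride should arrive anti to the C3 substituent, which gives the 2,3-cis product 16.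

**Further compounds**

F1 | step 9 | {2-[(3,5-bis(benzyloxy)phenoxy)methoxy]ethyl}trimethylsilane | C[Si](C)(C)CCOCOc1cc(OCc2ccccc2)cc(OCc2ccccc2)c1
F2 | step 9 | [2,4-bis(benzyloxy)-6-{[2-(trimethylsilyl)ethoxy]methoxy}phenyl]lithium | [Li]c1c(OCOCC[Si](C)(C)C)cc(OCc2ccccc2)cc1OCc2ccccc2
F3 | step 9 | (1S,2R)-3-[2,4-bis(benzyloxy)-6-{[2-(trimethylsilyl)ethoxy]methoxy}phenyl]-1-[3,5-bis(benzyloxy)-4-(methoxymethoxy)phenyl]-1-[(triisopropylsilyl)oxy]propan-2-ol | COCOc1c(OCc2ccccc2)cc([C@H](O[Si](C(C)C)(C(C)C)C(C)C)[C@H](O)Cc3c(OCOCC[Si](C)(C)C)cc(OCc2ccccc2)cc3OCc2ccccc2)cc1OCc2ccccc2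
F4 | step 9 | {(1S,2R)-3-[2,4-bis(benzyloxy)-6-{[2-(trimethylsilyl)ethoxy]methoxy}phenyl]-1-[3,5-bis(benzyloxy)-4-(methoxymethoxy)phenyl]-2-(methoxymethoxy)propoxy}triisopropylsilane | COCOc1c(OCc2ccccc2)cc([C@H](O[Si](C(C)C)(C(C)C)C(C)C)[C@H](OCOC)Cc3c(OCOCC[Si](C)(C)C)cc(OCc2ccccc2)cc3OCc2ccccc2)cc1OCc2ccccc2
F5 | step 9 | 3,5-bis(benzyloxy)-2-{(2R,3S)-3-[3,5-bis(benzyloxy)-4-(methoxymethoxy)phenyl]-3-hydroxy-2-(methoxymethoxy)propyl}phenol | COCOc1c(OCc2ccccc2)cc([C@H](O)[C@H](OCOC)Cc3c(O)cc(OCc2ccccc2)cc3OCc2ccccc2)cc1OCc2ccccc2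
F6 | step 7 | (1S,2S)-1-[3,5-bis(benzyloxy)-4-(methoxymethoxy)phenyl]-3-iodo-1-[(triisopropylsilyl)oxy]propan-2-ol | COCOc1c(OCc2ccccc2)cc([C@H](O[Si](C(C)C)(C(C)C)C(C)C)[C@H](O)CI)cc1OCc2ccccc2
F7 | step 7 | {(1S,2S)-1-[3,5-bis(benzyloxy)-4-(methoxymethoxy)phenyl]-3-iodo-2-(methoxymethoxy)propoxy}triisopropylsilane | COCOc1c(OCc2ccccc2)cc([C@H](O[Si](C(C)C)(C(C)C)C(C)C)[C@H](OCOC)CI)cc1OCc2ccccc2
F8 | step 11 | (R)-3-[4-(benzyloxy)-2,6-dihydroxyphenyl]-1-[3,5-bis(benzyloxy)-4-(methoxymethoxy)phenyl]-2-(methoxymethoxy)propan-1-one | COCOc1c(OCc2ccccc2)cc(C(=O)[C@H](OCOC)Cc3c(O)cc(OCc2ccccc2)cc3O)cc1OCc2ccccc2
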